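(The runs are simulated on assumed constants.)

Maple now holds more target than substrate: 19.7% against 4.3% after 40.0 h.

all flasks: substrate 0.51 M

| run | remark | time |
|---|---|---|
| maple | the very flask that is asked about, followed so far |  |
| flask |  | 10 d |

maple run (percent of the substrate charged)

| time / h | target / % | substrate / % |
|---|---|---|
| 8.00 | 28.8 | 22.6 |
| 15.0 | 27.9 | 11.9 |
| 25.0 | 25.2 | 7.3 |
| 30.0 | 22.3 | 6.3 |
| 40.0 | 19.7 | 4.3 |

(scatter of a reading: 0.5 percentage points)



- time up to 10 d at which target stands highest
- the amount of target, in percent of the substrate charged, at that time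

For the next person at the bench: maple's highest readings of target are 28.8% at 8.00 h and 27.9% at 15.0 h, and each later reading is lower. The maple ratio of target to substrate has climbed from 1.27 at 8.00 h to 3.54 at 30.0 h. The last reading is the reckoning's estimate of where it comes to rest, the late ratio 4.58, a quasi-equilibrium ratio. It is a reading, and its substrate value of 4.3% scatters by 0.5 percentage points. Leave maple closed and stirred, and expect a later substrate reading to give target:

[target] ≈ 4.58 × [substrate]

The forecast puts the top at 0.43 d with 29.4%, reasoning that “The maximum occurs where formation equals loss”.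

The flask reaches 29.7% at 0.507 d.

    target ⇌ isomer of the product (K = 2.30, k = 1.30 × 10⁻⁵ s⁻¹)
    intermediate → decomposed reagent (k = 4.20 × 10⁻⁶ s⁻¹)
    intermediate ⇌ target (K = 3.30, k = 1.30 × 10⁻⁴ s⁻¹)
    2 substrate → homo dimer (k = 3.90 × 10⁻⁵ M⁻¹ s⁻¹)
    substrate ⇌ intermediate (K = 1.30, k = 4.70 × 10⁻⁵ s⁻¹)

At 10.0 d the flask holds 2.54% of substrate, so the late ratio gives 11.6% of target, and it holds 11.4%. The neighbouring flask is charged with 0.13 M of substrate and reaches a top of 37.5%. At its end the neighbouring flask holds 3.54% of substrate, so the same ratio gives 16.2% of target, and it holds 15.7%.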